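**Plan**

- Retrosynthetic cuts, in this order: the C3–O feruloyl ester bond; the side-chain C3'–C4' bond (cross-metathesis, alkenes hydrogenated afterwards); the ring C4=C5 bond (ring-rearrangement metathesis); the N1–C6 bond (palladium allylic amination); the C3–C4 bond (vinyl addition to a D-alanine aldehyde equivalent).
- Forward order: acyclic O-silyl amino alcohol, N-cyclopentenylation, the piperidine ring (the only ring made; the carbocycle is consumed), N-Boc protection, chain extension, hydrogenation and desilylation, acylation, deprotection.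
- Enabling feature: C6, C5 and the side-chain carbons C3', C2', C1' are carried as a cyclopent-2-enyl ring on N1. Only the C4=C5 bond must then form to close the ring N1–C2–C3–C4–C5–C6, while the strained five-membered ring opens into the C6 but-3-enyl chain.
- Stereochemistry: C2 comes from D-alanine; C3 from chelation-controlled vinyl addition (threo); C6 from ligand-controlled, stereoconvergent allylic amination of a racemic carbonate. No later step creates a stereocentre.

Key step: step 7

Atom labels: piperidine N1, C2 (methyl), C3 (oxygen), C4, C5, C6; side chain C1' to C12'.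

Assumption on the chemistry: the (R,R)-enantiomer of the DACH-phenyl Trost ligand is taken as the one that steers the amine to the allyl terminus giving the (1S)-cyclopentenyl amine; if the sense proves opposite, the (S,S)-ligand is used and nothing else changes.

**Route**

Step 1
Reactants: 1 methyl D-alaninate hydrochloride
Product: 2 methyl (2R)-2-[(diphenylmethylidene)amino]propanoate
Conditions: Ph2C=NH (1.0 equiv), CH2Cl2, rt
Reagents that add atoms: benzophenone imine, N=C(c1ccccc1)c1ccccc1
Why: Transimination (Schiff-base exchange) of the amino ester salt is driven by precipitation of NH4Cl and does not touch the C2 stereocentre.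

Step 2
Reactants: 2 methyl (2R)-2-[(diphenylmethylidene)amino]propanoate; 3 vinylmagnesium bromide
Product: 6 (2R,3R)-2-[(diphenylmethylidene)amino]pent-4-en-3-ol, via aluminoxy acetal 4 (not isolated), via Schiff-base aldehyde 5 (not isolated)
Conditions: i-Bu2AlH (1.05 equiv), CH2Cl2, −78 °C; then 3 (3 equiv, THF), −78 °C → rt; aq. NaHCO3
Reagents that add atoms: none
Why: One-pot i-Bu2AlH half-reduction of a Schiff-base ester followed by chelation-controlled Grignard addition: the aluminoxy acetal releases the aldehyde as a five-membered chelate through the imine nitrogen, and the vinyl nucleophile should attack the face opposite the C2 methyl group (Cram chelate model), setting C3 as R (threo), while the hindered ketimine resists hydride and Grignard attack and the low temperature guards C2 against epimerisation.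

Step 3
Reactants: 6 (2R,3R)-2-[(diphenylmethylidene)amino]pent-4-en-3-ol
Product: 7 (2R,3R)-3-[(tert-butyldimethylsilyl)oxy]-N-(diphenylmethylidene)pent-4-en-2-amine
Conditions: TBSOTf (1.3 equiv), 2,6-lutidine, CH2Cl2, −78 → 0 °C
Reagents that add atoms: tert-butyldimethylsilyl trifluoromethanesulfonate, CC(C)(C)[Si](C)(C)OS(=O)(=O)C(F)(F)F
Why: Silyl ether formation with a silyl triflate and a hindered base is fast on secondary alcohols and traps the open-chain hydroxy imine.

Step 4
Reactants: 7 (2R,3R)-3-[(tert-butyldimethylsilyl)oxy]-N-(diphenylmethylidene)pent-4-en-2-amine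
Product: 8 (2R,3R)-3-[(tert-butyldimethylsilyl)oxy]pent-4-en-2-amine
Conditions: 15% aq. citric acid, THF, rt; then aq. K2CO3
Reagents that add atoms: none
Why: Mild acid hydrolysis of the ketimine frees the primary amine, and the weak acid should leave the secondary silyl ether intact.

Step 5
Reactants: 9 cyclopent-2-en-1-one
Product: 11 rac-cyclopent-2-en-1-yl methyl carbonate, via cyclopent-2-en-1-ol 10 (not isolated)
Conditions: NaBH4, CeCl3·7H2O, MeOH, 0 °C; extraction into CH2Cl2; then ClCO2Me, pyridine, 0 °C → rt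
Reagents that add atoms: methyl chloroformate, COC(=O)Cl
Why: Luche reduction gives clean 1,2-reduction of the enone, and acylation of the volatile allylic alcohol with the chloroformate (carbonate formation) supplies the ionisable leaving group.

Step 6
Reactants: 8 (2R,3R)-3-[(tert-butyldimethylsilyl)oxy]pent-4-en-2-amine; 11 rac-cyclopent-2-en-1-yl methyl carbonate
Product: 12 (2R,3R)-3-[(tert-butyldimethylsilyl)oxy]-N-[(1S)-cyclopent-2-en-1-yl]pent-4-en-2-amine
Conditions: Pd2(dba)3·CHCl3 (2.5 mol%), (R,R)-DACH-phenyl Trost ligand (7.5 mol%), CH2Cl2, rt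
Reagents that add atoms: none
Why: Tsuji–Trost asymmetric allylic amination: zerovalent palladium ionises both enantiomers of 11 to the same symmetrical η3-cyclopentenyl palladium complex with loss of CO2 and methoxide, and the chiral diphosphine directs outer-sphere attack of the primary amine to one of the two enantiotopic allyl termini, which sets C6 (the 1S centre of the cyclopentenyl group) stereoconvergently.

Step 7
Reactants: 12 (2R,3R)-3-[(tert-butyldimethylsilyl)oxy]-N-[(1S)-cyclopent-2-en-1-yl]pent-4-en-2-amine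
Product: 15 (2R,3R,6S)-6-(but-3-en-1-yl)-3-[(tert-butyldimethylsilyl)oxy]-2-methyl-1,2,3,6-tetrahydropyridine, via dienyl ammonium tosylate 13 (not isolated), via tetrahydropyridinium tosylate 14 (not isolated)
Conditions: TsOH·H2O (1.0 equiv), CH2Cl2, rt; then (H2IMes)(PCy3)Cl2Ru=CHPh (second-generation Grubbs catalyst, 5 mol%), ethene (1 atm), CH2Cl2 (0.01 M), 40 °C; aq. NaHCO3
Reagents that add atoms: none
Why: A ruthenium alkylidene generated at the terminal vinyl carbon C4 adds in an intramolecular [2+2] fashion across the cyclopentene double bond (C5=C3') and the metallacyclobutane cycloreverts, which forms the C4=C5 bond and leaves a new alkylidene at C3' that ethene turns into the terminal alkene; the alternative sequence of ring opening first and ring closure second ends at the same product, so the net change is an isomerisation. The closest known reaction type is ruthenium-catalysed ring-rearrangement metathesis of N-cycloalkenyl allylic amines, here run on the ammonium salt as is usual for basic amines in olefin metathesis. The six-membered ring N1–C2–C3–C4–C5–C6 closes in the ring-closing olefin metathesis mode while the five-membered carbocycle opens. No stereocentre is created: C2 and C3 are spectators and C6, although allylic, is not part of a reacting double bond, so its configuration is carried unchanged from the carbocycle to the heterocycle. The selectivity required is intramolecular rearrangement over oligomerisation and six- over eight-membered closure, which the three-atom link C3–C2–N1 between the two alkenes, the release of cyclopentene strain, high dilution and the ethene atmosphere should secure. Protonation as the tosylate keeps the nitrogen lone pair away from ruthenium.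

Step 8
Reactants: 16 8-bromooct-1-ene; 17 N-methoxy-N-methylacetamide
Product: 19 dec-9-en-2-one, via oct-7-enylmagnesium bromide 18 (not isolated)
Conditions: Mg, THF, rt → 40 °C; then 17, 0 °C; 1 M aq. HCl
Reagents that add atoms: none
Why: Grignard formation followed by Weinreb ketone synthesis, in which the chelated tetrahedral adduct holds until the quench so that addition stops at the methyl ketone.

Step 9
Reactants: 15 (2R,3R,6S)-6-(but-3-en-1-yl)-3-[(tert-butyldimethylsilyl)oxy]-2-methyl-1,2,3,6-tetrahydropyridine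
Product: 20 tert-butyl (2R,3R,6S)-6-(but-3-en-1-yl)-3-[(tert-butyldimethylsilyl)oxy]-2-methyl-3,6-dihydro-2H-pyridine-1-carboxylate
Conditions: Boc2O (2.5 equiv), i-Pr2NEt (1.5 equiv), THF, 55 °C
Reagents that add atoms: di-tert-butyl dicarbonate, CC(C)(C)OC(=O)OC(=O)OC(C)(C)C
Why: Carbamate formation (N-Boc protection) of the secondary amine, pushed by excess anhydride and gentle heating because nitrogen sits between two branched carbons; the carbamate removes the basic lone pair before the second metathesis and the hydrogenation, and the molecule holds no other nucleophile.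

Step 10
Reactants: 20 tert-butyl (2R,3R,6S)-6-(but-3-en-1-yl)-3-[(tert-butyldimethylsilyl)oxy]-2-methyl-3,6-dihydro-2H-pyridine-1-carboxylate; 19 dec-9-en-2-one
Product: 21 tert-butyl (2R,3R,6S)-3-[(tert-butyldimethylsilyl)oxy]-2-methyl-6-[(3E/Z)-11-oxododec-3-en-1-yl]-3,6-dihydro-2H-pyridine-1-carboxylate
Conditions: 19 (3 equiv), (H2IMes)Cl2Ru=CH(2-i-PrO-C6H4) (second-generation Hoveyda–Grubbs catalyst, 5 mol%), CH2Cl2, 40 °C
Reagents that add atoms: none
Why: Olefin cross-metathesis between two unhindered monosubstituted alkenes with the ketone partner in excess, driven by loss of ethene; the carbamate nitrogen does not bind ruthenium, the unstrained ring alkene flanked by two branched allylic carbons should stay out of the reaction, and the alkene geometry is irrelevant because the double bond is hydrogenated next.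

Step 11
Reactants: 21 tert-butyl (2R,3R,6S)-3-[(tert-butyldimethylsilyl)oxy]-2-methyl-6-[(3E/Z)-11-oxododec-3-en-1-yl]-3,6-dihydro-2H-pyridine-1-carboxylate
Product: 23 tert-butyl (2R,3R,6S)-3-hydroxy-2-methyl-6-(11-oxododecyl)piperidine-1-carboxylate, via saturated silyl ether 22 (not isolated)
Conditions: H2 (1 atm), Pd/C (10 wt%), EtOAc, rt; filtration; then HF·pyridine, pyridine–THF, 0 °C → rt; aq. NaHCO3
Reagents that add atoms: none
Why: Heterogeneous catalytic hydrogenation saturates both C=C bonds without creating a stereocentre and leaves the aliphatic ketone alone, the carbamate ruling out reductive amination of that ketone by the ring nitrogen; fluoride-driven desilylation (formation of the strong Si–F bond) under buffered, mildly acidic conditions then frees the C3 alcohol without cleaving the tert-butyl carbamate and without generating an alkoxide that could attack the carbamate carbonyl.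

Step 12
Reactants: 24 ferulic acid
Product: 25 (2E)-3-{4-[(tert-butoxycarbonyl)oxy]-3-methoxyphenyl}prop-2-enoic acid
Conditions: NaOH (2.1 equiv), Boc2O (1.2 equiv), THF–H2O, 0 °C → rt; then 1 M HCl to pH 3
Reagents that add atoms: di-tert-butyl dicarbonate, CC(C)(C)OC(=O)OC(=O)OC(C)(C)C
Why: Schotten–Baumann-type tert-butoxycarbonylation of the phenoxide; any mixed carboxylic–carbonic anhydride formed at the carboxylate is hydrolysed back in the aqueous base.

Step 13
Reactants: 23 tert-butyl (2R,3R,6S)-3-hydroxy-2-methyl-6-(11-oxododecyl)piperidine-1-carboxylate; 25 (2E)-3-{4-[(tert-butoxycarbonyl)oxy]-3-methoxyphenyl}prop-2-enoic acid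
Product: 27 tert-butyl (2R,3R,6S)-3-{[(2E)-3-{4-[(tert-butoxycarbonyl)oxy]-3-methoxyphenyl}prop-2-enoyl]oxy}-2-methyl-6-(11-oxododecyl)piperidine-1-carboxylate, via O-acylisourea 26 (not isolated)
Conditions: DCC (1.5 equiv), DMAP (0.2 equiv), 25 (1.5 equiv), CH2Cl2, 0 °C → rt
Reagents that add atoms: none
Why: Steglich esterification of the secondary alcohol through the O-acylisourea and the acylpyridinium ion; the N-Boc and O-Boc groups block amide formation and phenol acylation, and the configuration at C3 is retained because the C3–O bond is not broken.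

Step 14
Reactants: 27 tert-butyl (2R,3R,6S)-3-{[(2E)-3-{4-[(tert-butoxycarbonyl)oxy]-3-methoxyphenyl}prop-2-enoyl]oxy}-2-methyl-6-(11-oxododecyl)piperidine-1-carboxylate
Product: 28 (+)-3-O-feruloylcassine [(2R,3R,6S)-2-methyl-6-(11-oxododecyl)piperidin-3-yl (2E)-3-(4-hydroxy-3-methoxyphenyl)prop-2-enoate]
Conditions: TFA–CH2Cl2 (1:4), 0 °C; then aq. NaHCO3
Reagents that add atoms: none
Why: Acidolysis cleaves the tert-butyl carbamate and the aryl tert-butyl carbonate in one operation (loss of the tert-butyl cation, then decarboxylation), while the cinnamate ester, the ketone and the three stereocentres should be unaffected.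

**Compound list**

1 | methyl D-alaninate hydrochloride | C[C@@H](N)C(=O)OC.Cl | starting material
2 | methyl (2R)-2-[(diphenylmethylidene)amino]propanoate | C[C@@H](N=C(c1ccccc1)c1ccccc1)C(=O)OC | intermediate
3 | vinylmagnesium bromide | C=C[Mg]Br | starting material
4 | [(2R)-2-[(diphenylmethylidene)amino]-1-methoxypropoxy]bis(2-methylpropyl)alumane (aluminoxy acetal) | COC(O[Al](CC(C)C)CC(C)C)[C@@H](C)N=C(c1ccccc1)c1ccccc1 | intermediate (not isolated)
5 | (2R)-2-[(diphenylmethylidene)amino]propanal | O=C[C@@H](C)N=C(c1ccccc1)c1ccccc1 | intermediate (not isolated)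
6 | (2R,3R)-2-[(diphenylmethylidene)amino]pent-4-en-3-ol | C=C[C@@H](O)[C@@H](C)N=C(c1ccccc1)c1ccccc1 | intermediate
7 | (2R,3R)-3-[(tert-butyldimethylsilyl)oxy]-N-(diphenylmethylidene)pent-4-en-2-amine | C=C[C@@H](O[Si](C)(C)C(C)(C)C)[C@@H](C)N=C(c1ccccc1)c1ccccc1 | intermediate
8 | (2R,3R)-3-[(tert-butyldimethylsilyl)oxy]pent-4-en-2-amine | C=C[C@@H](O[Si](C)(C)C(C)(C)C)[C@@H](C)N | intermediate
9 | cyclopent-2-en-1-one | O=C1C=CCC1 | starting material
10 | rac-cyclopent-2-en-1-ol | OC1C=CCC1 | intermediate (not isolated)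
11 | rac-cyclopent-2-en-1-yl methyl carbonate | COC(=O)OC1C=CCC1 | intermediate
12 | (2R,3R)-3-[(tert-butyldimethylsilyl)oxy]-N-[(1S)-cyclopent-2-en-1-yl]pent-4-en-2-amine | C=C[C@@H](O[Si](C)(C)C(C)(C)C)[C@@H](C)N[C@@H]1C=CCC1 | intermediate
13 | (2R,3R)-3-[(tert-butyldimethylsilyl)oxy]-N-[(1S)-cyclopent-2-en-1-yl]pent-4-en-2-aminium 4-methylbenzenesulfonate | C=C[C@@H](O[Si](C)(C)C(C)(C)C)[C@@H](C)[NH2+][C@@H]1C=CCC1.Cc1ccc(cc1)S(=O)(=O)[O-] | intermediate (not isolated)
14 | (2R,3R,6S)-6-(but-3-en-1-yl)-3-[(tert-butyldimethylsilyl)oxy]-2-methyl-1,2,3,6-tetrahydropyridin-1-ium 4-methylbenzenesulfonate | CC(C)(C)[Si](C)(C)O[C@@H]1C=C[C@H](CCC=C)[NH2+][C@@H]1C.Cc1ccc(cc1)S(=O)(=O)[O-] | intermediate (not isolated)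
15 | (2R,3R,6S)-6-(but-3-en-1-yl)-3-[(tert-butyldimethylsilyl)oxy]-2-methyl-1,2,3,6-tetrahydropyridine | CC(C)(C)[Si](C)(C)O[C@@H]1C=C[C@H](CCC=C)N[C@@H]1C | intermediate
16 | 8-bromooct-1-ene | C=CCCCCCCBr | starting material
17 | N-methoxy-N-methylacetamide | CC(=O)N(C)OC | starting material
18 | oct-7-en-1-ylmagnesium bromide | C=CCCCCCC[Mg]Br | intermediate (not isolated)
19 | dec-9-en-2-one | CC(=O)CCCCCCC=C | intermediate
20 | tert-butyl (2R,3R,6S)-6-(but-3-en-1-yl)-3-[(tert-butyldimethylsilyl)oxy]-2-methyl-3,6-dihydro-2H-pyridine-1-carboxylate | CC(C)(C)[Si](C)(C)O[C@@H]1C=C[C@H](CCC=C)N(C(=O)OC(C)(C)C)[C@@H]1C | intermediate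
21 | tert-butyl (2R,3R,6S)-3-[(tert-butyldimethylsilyl)oxy]-2-methyl-6-[(3E/Z)-11-oxododec-3-en-1-yl]-3,6-dihydro-2H-pyridine-1-carboxylate (mixture of alkene isomers) | CC(C)(C)[Si](C)(C)O[C@@H]1C=C[C@H](CCC=CCCCCCCC(C)=O)N(C(=O)OC(C)(C)C)[C@@H]1C | intermediate
22 | tert-butyl (2R,3R,6S)-3-[(tert-butyldimethylsilyl)oxy]-2-methyl-6-(11-oxododecyl)piperidine-1-carboxylate | CC(C)(C)[Si](C)(C)O[C@@H]1CC[C@H](CCCCCCCCCCC(C)=O)N(C(=O)OC(C)(C)C)[C@@H]1C | intermediate (not isolated)
23 | tert-butyl (2R,3R,6S)-3-hydroxy-2-methyl-6-(11-oxododecyl)piperidine-1-carboxylate | O[C@@H]1CC[C@H](CCCCCCCCCCC(C)=O)N(C(=O)OC(C)(C)C)[C@@H]1C | intermediate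
24 | ferulic acid | COc1cc(/C=C/C(=O)O)ccc1O | starting material
25 | (2E)-3-{4-[(tert-butoxycarbonyl)oxy]-3-methoxyphenyl}prop-2-enoic acid | COc1cc(/C=C/C(=O)O)ccc1OC(=O)OC(C)(C)C | intermediate
26 | N,N'-dicyclohexyl-O-acylisourea of 25 | COc1cc(/C=C/C(=O)OC(=NC2CCCCC2)NC2CCCCC2)ccc1OC(=O)OC(C)(C)C | intermediate (not isolated)
27 | tert-butyl (2R,3R,6S)-3-{[(2E)-3-{4-[(tert-butoxycarbonyl)oxy]-3-methoxyphenyl}prop-2-enoyl]oxy}-2-methyl-6-(11-oxododecyl)piperidine-1-carboxylate | COc1cc(/C=C/C(=O)O[C@@H]2CC[C@H](CCCCCCCCCCC(C)=O)N(C(=O)OC(C)(C)C)[C@@H]2C)ccc1OC(=O)OC(C)(C)C | intermediate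
28 | (+)-3-O-feruloylcassine | COc1cc(/C=C/C(=O)O[C@@H]2CC[C@H](CCCCCCCCCCC(C)=O)N[C@@H]2C)ccc1O | target

**Totals and risks**

Total step count: 14. Longest linear sequence: 11 steps (steps 1, 2, 3, 4, 6, 7, 9, 10, 11, 13, 14); steps 5, 8 and 12 prepare the three side partners.

Steps most likely to fail:

Step 6. The α-branched, β-silyloxy amine may attack the allyl palladium complex slowly, and the chirality of the nucleophile may work against the ligand (mismatched double stereodifferentiation), lowering the selectivity at C6. The fallback changes the nucleophile class to a sulfonamide anion, an established partner for cyclic allyl carbonates with this ligand. It sets out from 8, which with 2-nitrobenzenesulfonyl chloride and Et3N in CH2Cl2 should give N-[(2R,3R)-3-[(tert-butyldimethylsilyl)oxy]pent-4-en-2-yl]-2-nitrobenzenesulfonamide F1. Allylation of F1 with 11 under Pd2(dba)3·CHCl3 and the same ligand should give N-[(1S)-cyclopent-2-en-1-yl]-N-[(2R,3R)-3-[(tert-butyldimethylsilyl)oxy]pent-4-en-2-yl]-2-nitrobenzenesulfonamide F2. Removal of the sulfonyl group with PhSH and K2CO3 in DMF comes back to the route at 12.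

Step 7. Traces of free amine may deactivate the ruthenium carbene, or intermolecular metathesis may outrun the intramolecular relay and give oligomers. The fallback masks nitrogen covalently as an amide, the substrate class on which this rearrangement is best established. It sets out from 12, which with trifluoroacetic anhydride and pyridine in CH2Cl2 should give N-[(1S)-cyclopent-2-en-1-yl]-N-[(2R,3R)-3-[(tert-butyldimethylsilyl)oxy]pent-4-en-2-yl]-2,2,2-trifluoroacetamide F3. The same ruthenium catalyst under ethene should rearrange F3 to 1-[(2R,3R,6S)-6-(but-3-en-1-yl)-3-[(tert-butyldimethylsilyl)oxy]-2-methyl-3,6-dihydropyridin-1(2H)-yl]-2,2,2-trifluoroethan-1-one F4. Cleavage of the amide with K2CO3 in aqueous MeOH at 50 °C comes back to the route at 15.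

Step 2. Over-reduction to the primary alcohol, a weak chelate giving poor facial selectivity at C3, or partial epimerisation at C2 would erode the threo amino alcohol. The fallback replaces substrate-controlled addition by catalyst-controlled ketone reduction; it sets out from 1 and comes back to the route at 8. Boc2O and Et3N should convert 1 into methyl N-(tert-butoxycarbonyl)-D-alaninate F5, and MeNHOMe·HCl with i-PrMgCl in THF at −20 °C should turn this into tert-butyl N-[(2R)-1-[methoxy(methyl)amino]-1-oxopropan-2-yl]carbamate F6. Lithium (trimethylsilyl)acetylide in THF at −78 °C should then give tert-butyl N-[(2R)-3-oxo-5-(trimethylsilyl)pent-4-yn-2-yl]carbamate F7. Asymmetric transfer hydrogenation of this alkynyl ketone with RuCl[(S,S)-TsDPEN](p-cymene) in i-PrOH (the catalyst enantiomer expected by the usual model to deliver the 3R alcohol) should give tert-butyl N-[(2R,3R)-3-hydroxy-5-(trimethylsilyl)pent-4-yn-2-yl]carbamate F8. K2CO3 in MeOH should remove the alkynyl silyl group to give tert-butyl N-[(2R,3R)-3-hydroxypent-4-yn-2-yl]carbamate F9, and TBSCl with imidazole in DMF should give tert-butyl N-[(2R,3R)-3-[(tert-butyldimethylsilyl)oxy]pent-4-yn-2-yl]carbamate F10. Semihydrogenation over Pd/CaCO3 poisoned with Pb(OAc)2 and quinoline should give tert-butyl N-[(2R,3R)-3-[(tert-butyldimethylsilyl)oxy]pent-4-en-2-yl]carbamate F11. TMSOTf and 2,6-lutidine in CH2Cl2 followed by MeOH should finally remove the carbamate without touching the silyl ether and give 8.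

**Further compounds**

F1 | step 6 | N-[(2R,3R)-3-[(tert-butyldimethylsilyl)oxy]pent-4-en-2-yl]-2-nitrobenzenesulfonamide | C=C[C@@H](O[Si](C)(C)C(C)(C)C)[C@@H](C)NS(=O)(=O)c1ccccc1[N+](=O)[O-]
F2 | step 6 | N-[(1S)-cyclopent-2-en-1-yl]-N-[(2R,3R)-3-[(tert-butyldimethylsilyl)oxy]pent-4-en-2-yl]-2-nitrobenzenesulfonamide | C=C[C@@H](O[Si](C)(C)C(C)(C)C)[C@@H](C)N([C@@H]1C=CCC1)S(=O)(=O)c1ccccc1[N+](=O)[O-]
F3 | step 7 | N-[(1S)-cyclopent-2-en-1-yl]-N-[(2R,3R)-3-[(tert-butyldimethylsilyl)oxy]pent-4-en-2-yl]-2,2,2-trifluoroacetamide | C=C[C@@H](O[Si](C)(C)C(C)(C)C)[C@@H](C)N([C@@H]1C=CCC1)C(=O)C(F)(F)F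
F4 | step 7 | 1-[(2R,3R,6S)-6-(but-3-en-1-yl)-3-[(tert-butyldimethylsilyl)oxy]-2-methyl-3,6-dihydropyridin-1(2H)-yl]-2,2,2-trifluoroethan-1-one | CC(C)(C)[Si](C)(C)O[C@@H]1C=C[C@H](CCC=C)N(C(=O)C(F)(F)F)[C@@H]1C
F5 | step 2 | methyl N-(tert-butoxycarbonyl)-D-alaninate | C[C@@H](NC(=O)OC(C)(C)C)C(=O)OC
F6 | step 2 | tert-butyl N-[(2R)-1-[methoxy(methyl)amino]-1-oxopropan-2-yl]carbamate | C[C@@H](NC(=O)OC(C)(C)C)C(=O)N(C)OC
F7 | step 2 | tert-butyl N-[(2R)-3-oxo-5-(trimethylsilyl)pent-4-yn-2-yl]carbamate | C[C@@H](NC(=O)OC(C)(C)C)C(=O)C#C[Si](C)(C)C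
F8 | step 2 | tert-butyl N-[(2R,3R)-3-hydroxy-5-(trimethylsilyl)pent-4-yn-2-yl]carbamate | C[Si](C)(C)C#C[C@@H](O)[C@@H](C)NC(=O)OC(C)(C)C
F9 | step 2 | tert-butyl N-[(2R,3R)-3-hydroxypent-4-yn-2-yl]carbamate | C#C[C@@H](O)[C@@H](C)NC(=O)OC(C)(C)C
F10 | step 2 | tert-butyl N-[(2R,3R)-3-[(tert-butyldimethylsilyl)oxy]pent-4-yn-2-yl]carbamate | C#C[C@@H](O[Si](C)(C)C(C)(C)C)[C@@H](C)NC(=O)OC(C)(C)C
F11 | step 2 | tert-butyl N-[(2R,3R)-3-[(tert-butyldimethylsilyl)oxy]pent-4-en-2-yl]carbamate | C=C[C@@H](O[Si](C)(C)C(C)(C)C)[C@@H](C)NC(=O)OC(C)(C)C
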